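**Atom labels used throughout.** C7 carries guaiacyl ring A, C7' carries the central syringyl ring B, C8 and C8' are the ring-fusion carbons, and C9 and C9' are the two OCH2 carbons. Ring 1 is O1–C7–C8–C8'–C9' and ring 2 is O2–C7'–C8'–C8–C9. The side chain is C7''(OH)–C8''(OAr)–C9''H2OH and bears ring C.

**Assumption.** Which enantiomer of the phosphoramidite delivers the (4S) centre of 6 cannot be settled on paper. The (S,S,S)-ligand is written, and its mirror image is used if the sense of induction turns out opposite.

## Analysis of the target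

The target is a sesquineolignan: a 2,6-diaryl-3,7-dioxabicyclo[3.3.0]octane (furofuran) whose ring B phenol oxygen carries a syringylglycerol unit (ring C) through an 8''–O–4' aryl ether. The bicycle holds four contiguous stereocentres (7R,8S,7'S,8'S). The ring fusion is cis, ring A at C7 is exo (trans to C9, on the convex face) and ring B at C7' is endo (cis to C9'), so the two halves are not related by symmetry and an oxidative dimerisation cannot deliver the core. The side chain adds a threo (syn) pair, (7''R,8''R), which is too far from the core to be controlled by it and needs reagent control. Sensitive features are the benzylic ether bonds C7–O1 and C7'–O2, the benzylic C7''–OH next to an electron-rich ring, and two free phenols. Acid ionises the benzylic ethers and would turn the kinetic endo aryl into the more stable exo one, and hydrogenolysis can cleave them. The difficulty is therefore threefold: an unsymmetrical exo/endo core in one absolute configuration, an endo centre that must be introduced late and kept away from equilibrating acid, and a ring B phenol that must be freed selectively beside the ring A phenol. The strategy rests on ring 1: O1 lies between the aryl-bearing C7 and an unsubstituted C9'H2, and C8 and C8' each carry one carbon branch (C9 and C7'). This is the pattern formed when an O–CH2–CH(vinyl) three-atom unit (O1, C9', C8') adds across the C7=C8 bond of an arylidene malonate.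

## Retrosynthetic reasoning

**30 from 29.** Both phenols are masked as benzyl ethers in 29. This is the last cut, so the para-hydroxybenzylic positions exist only in the final product. The forward step must remove two O-benzyl groups by hydrogenolysis without cleaving the benzylic C–O bonds of the core or the side chain.

**29 from 28.** The primary alcohol C9'' is traced back to an acyl group bound to a chiral oxazolidinone. Reductive removal of the auxiliary gives the 1,3-diol directly and touches neither side-chain stereocentre.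

**28 from 24 and 26.** The C7''–C8'' bond is cut between the two side-chain stereocentres, so both are set in one auxiliary-controlled syn aldol of imide 24 (through enolate 27) with aldehyde 26. A cut at O–C8'' was not chosen: it would need an SN2 reaction of the hindered 2,6-dimethoxyphenol at a secondary carbon next to a benzylic centre. Aldehyde 26 comes from 25 by O-benzylation.

**24 from 19 and 23; 19 from 18.** The aryl ether bond is made while C8'' is still a primary, carbonyl-activated CH2, where the hindered phenoxide of 19 can react. Reagent 23 comes from auxiliary 20 and acid bromide 21 through 22. Phenol 19 comes from silyl ether 18, whose ring B protecting group is orthogonal to the benzyl ether on ring A.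

**18 from 12 and 14 (through 15, 16 and 17).** The C7'–aryl bond and the C7'–H bond are cut. Forward, aryllithium 15 (from bromide 14, made from 13) adds to lactone 12, and hemiketal 16 is reduced through oxocarbenium ion 17. The endo aryl is the less stable arrangement, so it must be set kinetically and late. The cis-fused lactone provides the convex face from which hydride is delivered.

**12 from 11, 10, 9 and 8.** These are oxidation-state changes only. The C7' carbonyl comes from the vinyl group (aldehyde 10, trapped as lactol 11), and the O2–C9 bond comes from the ester of 8 reduced to alcohol 9. The lactol can close only when C9 and C7' are cis, which is the relation needed in the target.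

**8 from 6 (through 7).** One ester of the geminal diester is removed. The second ester served only to activate the alkene in the key step, and its removal creates the C8–H centre.

**6 from 3 and 4 (through 5).** This is the key disconnection: O1–C7 and C8–C8' are cut. It divides ring 1 into acceptor 3 (C7 and C8 with both future C9 candidates) and the three-atom unit of carbonate 4 (O1, C9', C8', with the vinyl group as latent C7'). No other pair of ring 1 bonds creates C7 and C8' in a single catalytic enantioselective event from an achiral and a racemic partner. The forward reaction must give branched allylation, one absolute configuration at C8' and aryl trans to vinyl.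

**3 from 1 and 2.** The C7=C8 bond is made by condensation of the aldehyde with the malonate.

## Alternatives that were turned down

**Alternative 1: ring contraction of a pyranone by Wolff rearrangement.**
- Disconnection: C8–C8' and O2–C9 of lactone A1 are cut, leading to the six-membered diazo ketone A2 (O1–C7–C8(N2)–C9(=O)–C8'–C9'), which already carries the C7' carbinol with ring B on C8'.
- Forward key step: irradiation expels nitrogen, C8' migrates from C9 to C8 with retention, and the C7' hydroxyl traps the ketene at C9. Ring 1 and the lactone ring 2 of A1 appear together.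
- For it: lactonisation dictates the cis ring fusion, and ring B with C7' is in place before the bicycle forms, so no late organometallic addition is needed. On the certainty of the C8 configuration it is stronger than the chosen route, which fixes C8 by equilibration.
- Against it: A2 needs three stereocentres set beforehand, among them an acyclic benzylic carbinol. That carbinol is β to the ketone, so base-mediated diazo transfer invites retro-aldol cleavage and dehydration. The carbene has a C7–H next to oxygen that can undergo a 1,2-shift to an enone, and O–H insertion of the C7' hydroxyl competes with ketene formation. The C9 carbonyl of A1 must still be reduced to CH2 beside the endo benzylic ether.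
- Comparison: A2 needs many steps before the key event, against two for the chosen route. In its place the chosen strategy offers a catalytic asymmetric entry from an achiral and a racemic partner, and an endo centre set by a late, shape-controlled reduction.

**Alternative 2: oxygen-to-carbon rearrangement of a dihydrodioxepine acetal (Petasis–Ferrier type).**
- Disconnection: the C7–C8 bond of formyl tetrahydrofuran A3 is cut, leading to the seven-membered acetal A4 (O1–C7–O–C9=C8–C8'–C9').
- Forward key step: a Lewis acid opens the acetal on its enol-ether side, and the enol carbon C8 attacks the oxocarbenium carbon C7. The ring contracts to ring 1 and C9 is released as an aldehyde.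
- For it: the C–C bond forms within an ion pair, without transition metal or chiral ligand. C9 arrives at a useful oxidation level, and ring B with the C7' oxygen is introduced early and convergently. On convergence it is stronger than the chosen route.
- Against it: A3 forms as C8 epimers, so C8 again depends on equilibration. C8' and C7' must come from an earlier asymmetric step. The enol ether of A4 needs a regioselective alkene isomerisation next to a stereocentre.
- Comparison: the chosen strategy gives up the early introduction of ring B but obtains the endo C7' kinetically, by hydride delivery to the convex face of a preformed bicycle.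

**Alternative 3: carbonyl ylide cycloaddition onto a chiral butenolide.**
- Disconnection: C8–C9 and C7'–C8' of lactone A5 are cut, leading to butenolide A6 (ring 1 with C9' as carbonyl and a C8=C8' double bond) and the silylmethyl mixed acetal A7 as ylide precursor.
- Forward key step: ionisation of A7 and fluoride desilylation give a non-stabilised carbonyl ylide, which adds across C8=C8' of A6 anti to ring A and closes ring 2.
- For it: it is the most convergent plan. Both bonds of ring 2 and three stereocentres arise in one step, and the single stereocentre of A6 directs the face. On step economy it is stronger than the chosen route.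
- Against it: the unsymmetrical ylide can add in two orientations. Nothing enforces the more hindered endo position of ring B. The γ-hydrogen of A6 at C7 is benzylic, allylic and next to oxygen, so the basic fluoride can racemise A6 through the 2-oxyfuran. The C9' carbonyl must later be reduced beside the endo benzylic ether.
- Comparison: the chosen route is longer, but each selectivity has its own control element: ligand for C8', reversibility for C7, ring strain and equilibration for C8, convex-face attack for C7', and an auxiliary for the side chain.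

Key step: step 2

## Route

Step 1
Reactants: 1 4-(benzyloxy)-3-methoxybenzaldehyde; 2 dimethyl malonate
Product: 3 dimethyl 2-[4-(benzyloxy)-3-methoxybenzylidene]malonate
Conditions: piperidine (0.1 equiv), AcOH (0.1 equiv), toluene, reflux, azeotropic removal of water
Reagents that add atoms: none
Why: Knoevenagel condensation through the iminium ion of the aldehyde, driven by removal of water; no stereocentre is formed and the benzyl ether is inert.

Step 2
Reactants: 3 dimethyl 2-[4-(benzyloxy)-3-methoxybenzylidene]malonate; 4 4-vinyl-1,3-dioxolan-2-one (racemic)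
Product: 6 dimethyl (2S,4S)-2-[4-(benzyloxy)-3-methoxyphenyl]-4-ethenyloxolane-3,3-dicarboxylate, via alkoxide π-allylpalladium zwitterion 5 (not isolated)
Conditions: Pd2(dba)3·CHCl3 (2.5 mol%), (11bS)-N,N-bis[(1S)-1-phenylethyl]dinaphtho[2,1-d:1',2'-f][1,3,2]dioxaphosphepin-4-amine (10 mol%), 4 (1.5 equiv), THF, 25–40 °C
Reagents that add atoms: none
Why: Zerovalent palladium ionises the allylic carbonate 4 with decarboxylation to zwitterion 5; its alkoxide adds to the benzylidene carbon C7 of 3 (oxa-Michael addition, bond O1–C7), and the malonate anion so formed attacks the internal allyl terminus C8' (bond C8–C8'), which releases the catalyst. The closest known reaction type is the palladium-catalysed decarboxylative (3+2) cycloaddition of vinylethylene carbonates with doubly activated alkenes. Ring 1 is closed in the C–C bond-forming event as a 5-exo attack of the tethered carbanion on the π-allyl unit; attack at the distal terminus would require a seven-membered ring, and this secures the branched regiochemistry. C8' is controlled by the phosphoramidite on palladium: the two diastereomeric π-allyl complexes from racemic 4 interconvert by π–σ–π isomerisation faster than they cyclise, so the racemate should converge on one enantiomer. C7 is set in the oxa-Michael step, which is reversible, so the ring closure selects the adduct whose transition state keeps ring A and the ligand-bearing allylpalladium unit on opposite faces of the forming ring, giving aryl trans to vinyl. The step needs branched regioselectivity, the trans relation and one absolute configuration; ring size, reversibility of the first bond and the ligand provide them, and the geminal diester leaves no acidic hydrogen through which 6 could ring-open or epimerise.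

Step 3
Reactants: 6 dimethyl (2S,4S)-2-[4-(benzyloxy)-3-methoxyphenyl]-4-ethenyloxolane-3,3-dicarboxylate
Product: 8 methyl (2R,3R,4S)-2-[4-(benzyloxy)-3-methoxyphenyl]-4-ethenyloxolane-3-carboxylate, via C3-epimeric monoester mixture 7 (not isolated)
Conditions: LiCl (3 equiv), H2O (2 equiv), DMSO, 150 °C; crude product, then NaOMe (0.2 equiv), MeOH, 25 °C
Reagents that add atoms: none
Why: Krapcho dealkoxycarbonylation (chloride attacks an ester methyl group, the carboxylate decarboxylates, water protonates the enolate) gives mixture 7, which methoxide equilibrates through the ester enolate towards 8, where the ester at C8 is trans to the large aryl group at C7 and cis only to the smaller vinyl group at C8'. Ring opening by β-elimination of O1 should not compete because the enolate π system at C8 is orthogonal to the endocyclic C7–O1 bond (the reverse of a 5-endo closure); the minor epimer is separated and resubmitted to methoxide.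

Step 4
Reactants: 8 methyl (2R,3R,4S)-2-[4-(benzyloxy)-3-methoxyphenyl]-4-ethenyloxolane-3-carboxylate
Product: 9 [(2R,3S,4S)-2-[4-(benzyloxy)-3-methoxyphenyl]-4-ethenyloxolan-3-yl]methanol
Conditions: LiAlH4, THF, 0 °C
Reagents that add atoms: none
Why: Hydride reduction of the ester to the primary alcohol C9–OH; the vinyl group, the benzyl ether and the three stereocentres are not affected.

Step 5
Reactants: 9 [(2R,3S,4S)-2-[4-(benzyloxy)-3-methoxyphenyl]-4-ethenyloxolan-3-yl]methanol
Product: 11 (3aS,4R,6aS)-4-[4-(benzyloxy)-3-methoxyphenyl]tetrahydro-1H,3H-furo[3,4-c]furan-1-ol (anomeric mixture), via hydroxy aldehyde 10 (not isolated)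
Conditions: O3, CH2Cl2/MeOH (4:1), −78 °C, Sudan red 7B as end-point indicator; then Me2S, −78 °C to rt
Reagents that add atoms: ozone, [O-][O+]=O
Why: Ozonolysis with reductive work-up cleaves the terminal alkene faster than the electron-rich arene at −78 °C, and the indicator dye marks the end point. Aldehyde 10 is trapped at once by the cis C9 hydroxyl as the cis-fused lactol, which also protects C8' from epimerisation.

Step 6
Reactants: 11 (3aS,4R,6aS)-4-[4-(benzyloxy)-3-methoxyphenyl]tetrahydro-1H,3H-furo[3,4-c]furan-1-ol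
Product: 12 (3aS,4R,6aS)-4-[4-(benzyloxy)-3-methoxyphenyl]tetrahydro-1H,3H-furo[3,4-c]furan-1-one
Conditions: TEMPO (0.1 equiv), PhI(OAc)2 (1.3 equiv), CH2Cl2, rt
Reagents that add atoms: none
Why: Oxoammonium oxidation of a lactol to the lactone under near-neutral conditions; C8', now α to the carbonyl, cannot epimerise productively because only the cis fusion of the two five-membered rings is low in strain.

Step 7
Reactants: 13 4-bromo-2,6-dimethoxyphenol
Product: 14 (4-bromo-2,6-dimethoxyphenoxy)(tert-butyl)dimethylsilane
Conditions: TBSCl (1.2 equiv), imidazole (2.5 equiv), DMF, rt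
Reagents that add atoms: tert-butyldimethylsilyl chloride, CC(C)(C)[Si](C)(C)Cl
Why: Standard silylation of a phenol; the silyl ether survives bromine–lithium exchange and is later removed by fluoride without touching the benzyl ether of ring A.

Step 8
Reactants: 14 (4-bromo-2,6-dimethoxyphenoxy)(tert-butyl)dimethylsilane; 12 (3aS,4R,6aS)-4-[4-(benzyloxy)-3-methoxyphenyl]tetrahydro-1H,3H-furo[3,4-c]furan-1-one
Product: 16 (3aS,4R,6aS)-4-[4-(benzyloxy)-3-methoxyphenyl]-1-[4-(tert-butyldimethylsilyloxy)-3,5-dimethoxyphenyl]tetrahydro-1H,3H-furo[3,4-c]furan-1-ol (anomeric mixture at C7'), via aryllithium 15 (not isolated)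
Conditions: 14 (1.2 equiv), n-BuLi (1.15 equiv), THF, −78 °C, 30 min; then 12, −78 °C; pH 7 buffer
Reagents that add atoms: none
Why: Bromine–lithium exchange gives 15, which should add only once to the γ-lactone because the tetrahedral lithium lactolate is stable at −78 °C. The configuration at the hemiketal carbon is of no consequence since it is ionised in the next step.

Step 9
Reactants: 16 (3aS,4R,6aS)-4-[4-(benzyloxy)-3-methoxyphenyl]-1-[4-(tert-butyldimethylsilyloxy)-3,5-dimethoxyphenyl]tetrahydro-1H,3H-furo[3,4-c]furan-1-ol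
Product: 18 (1R,3aS,4S,6aS)-1-[4-(benzyloxy)-3-methoxyphenyl]-4-[4-(tert-butyldimethylsilyloxy)-3,5-dimethoxyphenyl]tetrahydro-1H,3H-furo[3,4-c]furan, via oxocarbenium ion 17 (not isolated)
Conditions: Et3SiH (3 equiv), BF3·OEt2 (1.5 equiv), CH2Cl2, −78 to −40 °C; sat. aq NaHCO3 at −40 °C
Reagents that add atoms: none
Why: Ionic hydrogenation of a hemiketal: BF3 ionises 16 to the aryl-stabilised oxocarbenium ion 17, and the silane delivers hydride to C7' from the convex face of the cis-fused bicycle (the face of H8 and H8'), which places ring B endo. Low temperature and a cold basic quench should prevent acid equilibration of the benzylic ethers to the exo isomer and keep the aryl silyl ether intact.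

Step 10
Reactants: 18 (1R,3aS,4S,6aS)-1-[4-(benzyloxy)-3-methoxyphenyl]-4-[4-(tert-butyldimethylsilyloxy)-3,5-dimethoxyphenyl]tetrahydro-1H,3H-furo[3,4-c]furan
Product: 19 4-[(1S,3aS,4R,6aS)-4-[4-(benzyloxy)-3-methoxyphenyl]tetrahydro-1H,3H-furo[3,4-c]furan-1-yl]-2,6-dimethoxyphenol
Conditions: Bu4NF (1.1 equiv), THF, 0 °C
Reagents that add atoms: none
Why: Fluoride cleaves the aryl silyl ether through Si–F bond formation; the benzyl ether and the furofuran are inert, so only the ring B phenol is released.

Step 11
Reactants: 20 (S)-4-benzyloxazolidin-2-one; 21 bromoacetyl bromide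
Product: 23 (S)-4-benzyl-3-(2-bromoacetyl)oxazolidin-2-one, via lithium oxazolidinide 22 (not isolated)
Conditions: n-BuLi (1.0 equiv), THF, −78 °C; then 21 (1.1 equiv), −78 to 0 °C
Reagents that add atoms: none
Why: N-Acylation of the lithiated oxazolidinone at −78 °C, where the acyl bromide reacts much faster than the alkyl bromide; the stereocentre of the auxiliary is not involved.

Step 12
Reactants: 19 4-[(1S,3aS,4R,6aS)-4-[4-(benzyloxy)-3-methoxyphenyl]tetrahydro-1H,3H-furo[3,4-c]furan-1-yl]-2,6-dimethoxyphenol; 23 (S)-4-benzyl-3-(2-bromoacetyl)oxazolidin-2-one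
Product: 24 (S)-4-benzyl-3-[2-[4-[(1S,3aS,4R,6aS)-4-[4-(benzyloxy)-3-methoxyphenyl]tetrahydro-1H,3H-furo[3,4-c]furan-1-yl]-2,6-dimethoxyphenoxy]acetyl]oxazolidin-2-one
Conditions: 23 (1.2 equiv), K2CO3 (2 equiv), acetone, 40 °C
Reagents that add atoms: none
Why: Williamson ether synthesis: the hindered 2,6-dimethoxyphenoxide displaces bromide from the highly SN2-reactive α-bromo imide under mild carbonate conditions. Acyl transfer from the imide to the phenoxide is uphill because the oxazolidinone is the weaker acid, so it stays reversible and unproductive.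

Step 13
Reactants: 25 4-hydroxy-3,5-dimethoxybenzaldehyde (syringaldehyde)
Product: 26 4-(benzyloxy)-3,5-dimethoxybenzaldehyde
Conditions: BnBr (1.2 equiv), K2CO3 (2 equiv), DMF, 60 °C
Reagents that add atoms: benzyl bromide, BrCc1ccccc1
Why: Williamson benzylation of the phenol; the benzyl ether matches the one on ring A, so both can be removed together in the last step.

Step 14
Reactants: 24 (S)-4-benzyl-3-[2-[4-[(1S,3aS,4R,6aS)-4-[4-(benzyloxy)-3-methoxyphenyl]tetrahydro-1H,3H-furo[3,4-c]furan-1-yl]-2,6-dimethoxyphenoxy]acetyl]oxazolidin-2-one; 26 4-(benzyloxy)-3,5-dimethoxybenzaldehyde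
Product: 28 (S)-4-benzyl-3-[(2S,3R)-3-[4-(benzyloxy)-3,5-dimethoxyphenyl]-2-[4-[(1S,3aS,4R,6aS)-4-[4-(benzyloxy)-3-methoxyphenyl]tetrahydro-1H,3H-furo[3,4-c]furan-1-yl]-2,6-dimethoxyphenoxy]-3-hydroxypropanoyl]oxazolidin-2-one, via Z boron enolate 27 (not isolated)
Conditions: Bu2BOTf (1.3 equiv), iPr2NEt (1.6 equiv), CH2Cl2, −78 to 0 °C; then 26 (1.5 equiv), −78 to 0 °C; pH 7 buffer, MeOH, 30% H2O2, 0 °C
Reagents that add atoms: none
Why: Evans syn aldol reaction of a glycolate-type imide: soft enolisation gives the Z boron enolate 27, which reacts through a closed chair (Zimmerman–Traxler) transition state on the enolate face not shielded by the benzyl group of the (S)-auxiliary. This sets (2S,3R), the syn pair that becomes threo (7''R,8''R) after reduction; the auxiliary should override any influence of the remote core stereocentres.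

Step 15
Reactants: 28 (S)-4-benzyl-3-[(2S,3R)-3-[4-(benzyloxy)-3,5-dimethoxyphenyl]-2-[4-[(1S,3aS,4R,6aS)-4-[4-(benzyloxy)-3-methoxyphenyl]tetrahydro-1H,3H-furo[3,4-c]furan-1-yl]-2,6-dimethoxyphenoxy]-3-hydroxypropanoyl]oxazolidin-2-one
Product: 29 (1R,2R)-1-[4-(benzyloxy)-3,5-dimethoxyphenyl]-2-[4-[(1S,3aS,4R,6aS)-4-[4-(benzyloxy)-3-methoxyphenyl]tetrahydro-1H,3H-furo[3,4-c]furan-1-yl]-2,6-dimethoxyphenoxy]propane-1,3-diol
Conditions: LiBH4 (2 equiv), MeOH (2 equiv), THF, 0 °C
Reagents that add atoms: none
Why: Reductive cleavage of the N-acyl oxazolidinone gives the primary alcohol C9''–OH and releases the auxiliary; the mild hydride at 0 °C should avoid retro-aldol cleavage and leaves both new stereocentres untouched.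

Step 16
Reactants: 29 (1R,2R)-1-[4-(benzyloxy)-3,5-dimethoxyphenyl]-2-[4-[(1S,3aS,4R,6aS)-4-[4-(benzyloxy)-3-methoxyphenyl]tetrahydro-1H,3H-furo[3,4-c]furan-1-yl]-2,6-dimethoxyphenoxy]propane-1,3-diol
Product: 30 (1R,2R)-1-(4-hydroxy-3,5-dimethoxyphenyl)-2-[4-[(1S,3aS,4R,6aS)-4-(4-hydroxy-3-methoxyphenyl)tetrahydro-1H,3H-furo[3,4-c]furan-1-yl]-2,6-dimethoxyphenoxy]propane-1,3-diol
Conditions: H2 (1 atm), 10% Pd/C, EtOAc/EtOH (1:1), rt, stopped when both benzyl groups are gone
Reagents that add atoms: none
Why: Catalytic hydrogenolysis of the two aryl benzyl ethers; in a neutral medium the ArO–CH2Ph bonds should be cleaved much faster than the benzylic ether bonds of the furofuran or the benzylic C7''–OH bond, so no stereocentre is affected.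

## Compound list

1 | 4-(benzyloxy)-3-methoxybenzaldehyde | COc1cc(C=O)ccc1OCc1ccccc1 | starting material
2 | dimethyl malonate | COC(=O)CC(=O)OC | starting material
3 | dimethyl 2-[4-(benzyloxy)-3-methoxybenzylidene]malonate | COC(=O)C(=Cc1ccc(OCc2ccccc2)c(OC)c1)C(=O)OC | intermediate
4 | 4-vinyl-1,3-dioxolan-2-one (racemic) | C=CC1COC(=O)O1 | starting material
5 | alkoxide π-allylpalladium zwitterion from 4 (ligand omitted, drawn as a σ-allyl form) | [O-]CC=CC[Pd+] | intermediate (not isolated)
6 | dimethyl (2S,4S)-2-[4-(benzyloxy)-3-methoxyphenyl]-4-ethenyloxolane-3,3-dicarboxylate (aryl trans to vinyl) | COc1cc([C@@H]2OC[C@@H](C=C)C2(C(=O)OC)C(=O)OC)ccc1OCc1ccccc1 | intermediate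
7 | methyl (2R,4S)-2-[4-(benzyloxy)-3-methoxyphenyl]-4-ethenyloxolane-3-carboxylate, mixture of C3 epimers | COc1cc([C@@H]2OC[C@@H](C=C)C2C(=O)OC)ccc1OCc1ccccc1 | intermediate (not isolated)
8 | methyl (2R,3R,4S)-2-[4-(benzyloxy)-3-methoxyphenyl]-4-ethenyloxolane-3-carboxylate (ester trans to aryl, cis to vinyl) | COc1cc([C@@H]2OC[C@@H](C=C)[C@H]2C(=O)OC)ccc1OCc1ccccc1 | intermediate
9 | [(2R,3S,4S)-2-[4-(benzyloxy)-3-methoxyphenyl]-4-ethenyloxolan-3-yl]methanol | COc1cc([C@@H]2OC[C@@H](C=C)[C@H]2CO)ccc1OCc1ccccc1 | intermediate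
10 | (3S,4S,5R)-5-[4-(benzyloxy)-3-methoxyphenyl]-4-(hydroxymethyl)oxolane-3-carbaldehyde | COc1cc([C@@H]2OC[C@@H](C=O)[C@H]2CO)ccc1OCc1ccccc1 | intermediate (not isolated)
11 | (3aS,4R,6aS)-4-[4-(benzyloxy)-3-methoxyphenyl]tetrahydro-1H,3H-furo[3,4-c]furan-1-ol (cis-fused lactol, anomeric mixture) | COc1cc([C@@H]2OC[C@@H]3[C@H]2COC3O)ccc1OCc1ccccc1 | intermediate
12 | (3aS,4R,6aS)-4-[4-(benzyloxy)-3-methoxyphenyl]tetrahydro-1H,3H-furo[3,4-c]furan-1-one (cis-fused lactone, carbonyl at C7', ring A exo) | COc1cc([C@@H]2OC[C@@H]3[C@H]2COC3=O)ccc1OCc1ccccc1 | intermediate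
13 | 4-bromo-2,6-dimethoxyphenol | COc1cc(Br)cc(OC)c1O | starting material
14 | (4-bromo-2,6-dimethoxyphenoxy)(tert-butyl)dimethylsilane | COc1cc(Br)cc(OC)c1O[Si](C)(C)C(C)(C)C | intermediate
15 | [4-(tert-butyldimethylsilyloxy)-3,5-dimethoxyphenyl]lithium | [Li]c1cc(OC)c(O[Si](C)(C)C(C)(C)C)c(OC)c1 | intermediate (not isolated)
16 | (3aS,4R,6aS)-4-[4-(benzyloxy)-3-methoxyphenyl]-1-[4-(tert-butyldimethylsilyloxy)-3,5-dimethoxyphenyl]tetrahydro-1H,3H-furo[3,4-c]furan-1-ol (hemiketal, anomeric mixture) | COc1cc([C@@H]2OC[C@@H]3[C@H]2COC3(O)c2cc(OC)c(O[Si](C)(C)C(C)(C)C)c(OC)c2)ccc1OCc1ccccc1 | intermediate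
17 | cyclic oxocarbenium ion of 16 (O2=C7' cation bearing ring B) | COc1cc([C@@H]2OC[C@@H]3[C@H]2C[O+]=C3c2cc(OC)c(O[Si](C)(C)C(C)(C)C)c(OC)c2)ccc1OCc1ccccc1 | intermediate (not isolated)
18 | (1R,3aS,4S,6aS)-1-[4-(benzyloxy)-3-methoxyphenyl]-4-[4-(tert-butyldimethylsilyloxy)-3,5-dimethoxyphenyl]tetrahydro-1H,3H-furo[3,4-c]furan (ring A exo, ring B endo) | COc1cc([C@@H]2OC[C@@H]3[C@H]2CO[C@@H]3c2cc(OC)c(O[Si](C)(C)C(C)(C)C)c(OC)c2)ccc1OCc1ccccc1 | intermediate
19 | 4-[(1S,3aS,4R,6aS)-4-[4-(benzyloxy)-3-methoxyphenyl]tetrahydro-1H,3H-furo[3,4-c]furan-1-yl]-2,6-dimethoxyphenol | COc1cc([C@@H]2OC[C@@H]3[C@H]2CO[C@@H]3c2cc(OC)c(O)c(OC)c2)ccc1OCc1ccccc1 | intermediate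
20 | (S)-4-benzyloxazolidin-2-one | O=C1OC[C@H](Cc2ccccc2)N1 | starting material
21 | bromoacetyl bromide | BrCC(Br)=O | starting material
22 | lithium (S)-4-benzyl-2-oxooxazolidin-3-ide | [Li]N1C(=O)OC[C@@H]1Cc1ccccc1 | intermediate (not isolated)
23 | (S)-4-benzyl-3-(2-bromoacetyl)oxazolidin-2-one | O=C(CBr)N1C(=O)OC[C@@H]1Cc1ccccc1 | intermediate
24 | (S)-4-benzyl-3-[2-[4-[(1S,3aS,4R,6aS)-4-[4-(benzyloxy)-3-methoxyphenyl]tetrahydro-1H,3H-furo[3,4-c]furan-1-yl]-2,6-dimethoxyphenoxy]acetyl]oxazolidin-2-one | COc1cc([C@@H]2OC[C@@H]3[C@H]2CO[C@@H]3c2cc(OC)c(OCC(=O)N4C(=O)OC[C@@H]4Cc4ccccc4)c(OC)c2)ccc1OCc1ccccc1 | intermediate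
25 | 4-hydroxy-3,5-dimethoxybenzaldehyde (syringaldehyde) | COc1cc(C=O)cc(OC)c1O | starting material
26 | 4-(benzyloxy)-3,5-dimethoxybenzaldehyde | COc1cc(C=O)cc(OC)c1OCc1ccccc1 | intermediate
27 | dibutylboron Z-enolate of imide 24 | COc1cc([C@@H]2OC[C@@H]3[C@H]2CO[C@@H]3c2cc(OC)c(O/C=C(\OB(CCCC)CCCC)N4C(=O)OC[C@@H]4Cc4ccccc4)c(OC)c2)ccc1OCc1ccccc1 | intermediate (not isolated)
28 | (S)-4-benzyl-3-[(2S,3R)-3-[4-(benzyloxy)-3,5-dimethoxyphenyl]-2-[4-[(1S,3aS,4R,6aS)-4-[4-(benzyloxy)-3-methoxyphenyl]tetrahydro-1H,3H-furo[3,4-c]furan-1-yl]-2,6-dimethoxyphenoxy]-3-hydroxypropanoyl]oxazolidin-2-one (syn aldol adduct) | COc1cc([C@@H]2OC[C@@H]3[C@H]2CO[C@@H]3c2cc(OC)c(O[C@H](C(=O)N4C(=O)OC[C@@H]4Cc4ccccc4)[C@H](O)c4cc(OC)c(OCc5ccccc5)c(OC)c4)c(OC)c2)ccc1OCc1ccccc1 | intermediate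
29 | (1R,2R)-1-[4-(benzyloxy)-3,5-dimethoxyphenyl]-2-[4-[(1S,3aS,4R,6aS)-4-[4-(benzyloxy)-3-methoxyphenyl]tetrahydro-1H,3H-furo[3,4-c]furan-1-yl]-2,6-dimethoxyphenoxy]propane-1,3-diol | COc1cc([C@@H]2OC[C@@H]3[C@H]2CO[C@@H]3c2cc(OC)c(O[C@H](CO)[C@H](O)c3cc(OC)c(OCc4ccccc4)c(OC)c3)c(OC)c2)ccc1OCc1ccccc1 | intermediate
30 | (1R,2R)-1-(4-hydroxy-3,5-dimethoxyphenyl)-2-[4-[(1S,3aS,4R,6aS)-4-(4-hydroxy-3-methoxyphenyl)tetrahydro-1H,3H-furo[3,4-c]furan-1-yl]-2,6-dimethoxyphenoxy]propane-1,3-diol (CNP0317965.1; 7R,8S,7'S,8'S,7''R,8''R) | COc1cc([C@@H]2OC[C@@H]3[C@H]2CO[C@@H]3c2cc(OC)c(O[C@H](CO)[C@H](O)c3cc(OC)c(O)c(OC)c3)c(OC)c2)ccc1O | target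

## Step count and least certain steps

Total: 16 steps. Longest linear sequence: 13 steps (steps 1, 2, 3, 4, 5, 6, 8, 9, 10, 12, 14, 15 and 16) from aldehyde 1. Steps 7, 11 and 13 prepare the side fragments 14, 23 and 26.

**Step 2 (key step).**
- Risk: the conjugate addition of the alkoxide of 5 to the electron-rich benzylidene malonate may be too slow, so that the zwitterion is lost to proton transfer and oligomerisation. Enantiocontrol in the allylation may also be incomplete. A shortfall in trans selectivity at C7 is less serious, because ring A occupies the thermodynamically preferred exo position in lactone 12 and acid equilibration of the benzylic centre there would correct it.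
- Fallback (sets out from 1, comes back at 7): aldehyde 1 is condensed with 2,2-dimethyl-1,3-dioxane-4,6-dione (Meldrum's acid; piperidine/AcOH cat., rt) to the much more electrophilic alkylidene dioxanedione F1. The same palladium annulation with 4 gives the spiro adduct F2. Heating F2 in MeOH/pyridine opens the dioxanedione to the malonic half ester F3, which decarboxylates on further heating to the monoester mixture 7. The route continues with the methoxide equilibration of step 3.

**Step 3.**
- Risk: the equilibrium at C8 may not favour the ester trans to ring A clearly enough, and C7 may be scrambled by reversible ring opening at 150 °C.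
- Fallback (sets out from 6, comes back at 12): ozonolysis of 6 with NaBH4 work-up gives the hydroxy diester F4. Its primary alcohol closes onto the cis ester (spontaneously or with cat. TsOH) to the lactone ester F5. Krapcho dealkoxycarbonylation of the remaining methyl ester gives the cis-fused C9 lactone F6, in which the ring fusion fixes C8 without any equilibrium. LiAlH4 gives the diol F7. Oxidative lactonisation with TEMPO/PhI(OAc)2 should start at the less hindered C7' carbinol (flanked by C9'H2, whereas the C9 carbinol is flanked by the aryl-bearing C7) and returns to lactone 12.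

**Step 9.**
- Risk: acid-promoted ionisation of the new benzylic ether may erode the endo selectivity by equilibration towards exo. Over-reduction by a second ionisation and loss of the silyl ether under BF3 are further risks.
- Fallback (sets out from 16, comes back at 18): hemiketal 16 is dehydrated (MsCl, Et3N, CH2Cl2, 0 °C) to the bicyclic enol ether F8 with a C7'=C8' double bond. Hydrogenation over Rh/Al2O3 (H2 1 atm, EtOAc) leaves the benzyl ether alone. Syn addition from the convex face is the only way to restore the cis ring fusion, so H7' and H8' become cis and ring B endo. This gives 18 without a Lewis acid.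

**Step 12.**
- Risk: O-alkylation of the hindered phenoxide may be slow, so that acyl transfer from the imide or base-induced loss of the oxazolidinone takes over.
- Fallback (sets out from 19, comes back at 24): phenol 19 is alkylated with methyl bromoacetate (K2CO3, acetone) to the methyl aryloxyacetate F9. Saponification (LiOH, THF/H2O) gives the aryloxyacetic acid F10. Activation as the mixed pivalic anhydride F11 (PivCl, Et3N, THF, −20 °C) and acylation of oxazolidinone 20 (LiCl, Et3N) give imide 24.

**Step 16.**
- Risk: hydrogenolysis may not stop at the two aryl benzyl ethers. The benzylic C–O bonds of the furofuran (above all the strained endo C7'–O2) or the C7''–OH bond may be cleaved once the para-phenols are free.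
- Fallback (sets out from 12, comes back at 30): the benzyl group is removed at lactone 12, where only one benzylic ether is present (H2, Pd/C, EtOAc), to give the phenol lactone F12. Allylation (allyl bromide, K2CO3, acetone) gives the allyl ether lactone F13. Aryllithium 15 adds to F13 to give the hemiketal F14, which is reduced as in step 9 through the oxocarbenium ion F15 to the furofuran F16. Fluoride gives the phenol F17, and alkylation with 23 gives the imide F18. Syringaldehyde 25 is allylated to 4-(allyloxy)-3,5-dimethoxybenzaldehyde F19. The boron enolate F20 of F18 adds to F19 as in step 14 to give the aldol adduct F21, and LiBH4 gives the diol F22. Both allyl ethers are then removed with Pd(PPh3)4 (5 mol%) and morpholine in THF at rt to give 30, so that no hydrogenation catalyst meets the furofuran.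

## Further compounds

F1 | step 2 | 5-[4-(benzyloxy)-3-methoxybenzylidene]-2,2-dimethyl-1,3-dioxane-4,6-dione | COc1cc(C=C2C(=O)OC(C)(C)OC2=O)ccc1OCc1ccccc1
F2 | step 2 | (1S,4S)-1-[4-(benzyloxy)-3-methoxyphenyl]-4-ethenyl-8,8-dimethyl-2,7,9-trioxaspiro[4.5]decane-6,10-dione | COc1cc([C@@H]2OC[C@@H](C=C)C23C(=O)OC(C)(C)OC3=O)ccc1OCc1ccccc1
F3 | step 2 | (2S,4S)-2-[4-(benzyloxy)-3-methoxyphenyl]-4-ethenyl-3-(methoxycarbonyl)oxolane-3-carboxylic acid (C3 epimers) | COc1cc([C@@H]2OC[C@@H](C=C)C2(C(=O)O)C(=O)OC)ccc1OCc1ccccc1
F4 | step 3 | dimethyl (2S,4R)-2-[4-(benzyloxy)-3-methoxyphenyl]-4-(hydroxymethyl)oxolane-3,3-dicarboxylate | COc1cc([C@@H]2OC[C@@H](CO)C2(C(=O)OC)C(=O)OC)ccc1OCc1ccccc1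
F5 | step 3 | cis-fused lactone ester: methyl 4-[4-(benzyloxy)-3-methoxyphenyl]-3-oxotetrahydro-1H,3H-furo[3,4-c]furan-3a-carboxylate (lactone carbonyl at C9, methyl ester on C8 cis to ring A) | COc1cc([C@@H]2OC[C@H]3COC(=O)[C@@]23C(=O)OC)ccc1OCc1ccccc1
F6 | step 3 | cis-fused 6-[4-(benzyloxy)-3-methoxyphenyl]tetrahydro-1H,3H-furo[3,4-c]furan-1-one (lactone carbonyl at C9, ring A exo) | COc1cc([C@@H]2OC[C@H]3COC(=O)[C@@H]23)ccc1OCc1ccccc1
F7 | step 3 | [(2R,3S,4R)-2-[4-(benzyloxy)-3-methoxyphenyl]oxolane-3,4-diyl]dimethanol | COc1cc([C@@H]2OC[C@@H](CO)[C@H]2CO)ccc1OCc1ccccc1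
F8 | step 9 | bicyclic enol ether of 16 (C7'=C8' double bond, C7 and C8 as in 18) | COc1cc([C@@H]2OCC3=C(c4cc(OC)c(O[Si](C)(C)C(C)(C)C)c(OC)c4)OC[C@H]32)ccc1OCc1ccccc1
F9 | step 12 | methyl 2-[4-[(1S,3aS,4R,6aS)-4-[4-(benzyloxy)-3-methoxyphenyl]tetrahydro-1H,3H-furo[3,4-c]furan-1-yl]-2,6-dimethoxyphenoxy]acetate | COc1cc([C@@H]2OC[C@@H]3[C@H]2CO[C@@H]3c2cc(OC)c(OCC(=O)OC)c(OC)c2)ccc1OCc1ccccc1
F10 | step 12 | 2-[4-[(1S,3aS,4R,6aS)-4-[4-(benzyloxy)-3-methoxyphenyl]tetrahydro-1H,3H-furo[3,4-c]furan-1-yl]-2,6-dimethoxyphenoxy]acetic acid | COc1cc([C@@H]2OC[C@@H]3[C@H]2CO[C@@H]3c2cc(OC)c(OCC(=O)O)c(OC)c2)ccc1OCc1ccccc1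
F11 | step 12 | mixed pivalic anhydride of acid F10 | COc1cc([C@@H]2OC[C@@H]3[C@H]2CO[C@@H]3c2cc(OC)c(OCC(=O)OC(=O)C(C)(C)C)c(OC)c2)ccc1OCc1ccccc1
F12 | step 16 | (3aS,4R,6aS)-4-(4-hydroxy-3-methoxyphenyl)tetrahydro-1H,3H-furo[3,4-c]furan-1-one | COc1cc([C@@H]2OC[C@@H]3[C@H]2COC3=O)ccc1O
F13 | step 16 | (3aS,4R,6aS)-4-[4-(allyloxy)-3-methoxyphenyl]tetrahydro-1H,3H-furo[3,4-c]furan-1-one | COc1cc([C@@H]2OC[C@@H]3[C@H]2COC3=O)ccc1OCC=C
F14 | step 16 | hemiketal from F13 and 15 (ring A allyl ether, ring B silyl ether, anomeric mixture) | COc1cc([C@@H]2OC[C@@H]3[C@H]2COC3(O)c2cc(OC)c(O[Si](C)(C)C(C)(C)C)c(OC)c2)ccc1OCC=C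
F15 | step 16 | cyclic oxocarbenium ion of F14 | COc1cc([C@@H]2OC[C@@H]3[C@H]2C[O+]=C3c2cc(OC)c(O[Si](C)(C)C(C)(C)C)c(OC)c2)ccc1OCC=C
F16 | step 16 | (1R,3aS,4S,6aS)-1-[4-(allyloxy)-3-methoxyphenyl]-4-[4-(tert-butyldimethylsilyloxy)-3,5-dimethoxyphenyl]tetrahydro-1H,3H-furo[3,4-c]furan | COc1cc([C@@H]2OC[C@@H]3[C@H]2CO[C@@H]3c2cc(OC)c(O[Si](C)(C)C(C)(C)C)c(OC)c2)ccc1OCC=C
F17 | step 16 | 4-[(1S,3aS,4R,6aS)-4-[4-(allyloxy)-3-methoxyphenyl]tetrahydro-1H,3H-furo[3,4-c]furan-1-yl]-2,6-dimethoxyphenol | COc1cc([C@@H]2OC[C@@H]3[C@H]2CO[C@@H]3c2cc(OC)c(O)c(OC)c2)ccc1OCC=C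
F18 | step 16 | aryloxyacetyl imide analogous to 24 with an allyl ether on ring A | COc1cc([C@@H]2OC[C@@H]3[C@H]2CO[C@@H]3c2cc(OC)c(OCC(=O)N4C(=O)OC[C@@H]4Cc4ccccc4)c(OC)c2)ccc1OCC=C
F19 | step 16 | 4-(allyloxy)-3,5-dimethoxybenzaldehyde | COc1cc(C=O)cc(OC)c1OCC=C
F20 | step 16 | dibutylboron Z-enolate of imide F18 | COc1cc([C@@H]2OC[C@@H]3[C@H]2CO[C@@H]3c2cc(OC)c(O/C=C(\OB(CCCC)CCCC)N4C(=O)OC[C@@H]4Cc4ccccc4)c(OC)c2)ccc1OCC=C
F21 | step 16 | (2S,3R) syn aldol adduct analogous to 28 with allyl ethers on rings A and C | COc1cc([C@@H]2OC[C@@H]3[C@H]2CO[C@@H]3c2cc(OC)c(O[C@H](C(=O)N4C(=O)OC[C@@H]4Cc4ccccc4)[C@H](O)c4cc(OC)c(OCC=C)c(OC)c4)c(OC)c2)ccc1OCC=C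
F22 | step 16 | (1R,2R)-diol analogous to 29 with allyl ethers on rings A and C | COc1cc([C@@H]2OC[C@@H]3[C@H]2CO[C@@H]3c2cc(OC)c(O[C@H](CO)[C@H](O)c3cc(OC)c(OCC=C)c(OC)c3)c(OC)c2)ccc1OCC=C
A1 | alternative 1 | exo,endo-diaryl furofuranone with the lactone carbonyl at C9 | COc1cc([C@@H]2OC[C@@H]3[C@H]2C(=O)O[C@@H]3c2cc(OC)c(O[Si](C)(C)C(C)(C)C)c(OC)c2)ccc1OCc1ccccc1
A2 | alternative 1 | 2-aryl-3-diazo-5-[hydroxy(aryl)methyl]tetrahydropyran-4-one with C7, C8' and C7' as in A1 | COc1cc([C@@H]2OC[C@@H]([C@H](O)c3cc(OC)c(O[Si](C)(C)C(C)(C)C)c(OC)c3)C(=O)C2=[N+]=[N-])ccc1OCc1ccccc1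
A3 | alternative 2 | 2-aryl-3-formyltetrahydrofuran carrying the silylated C7' carbinol arm on C8' (C8 epimers) | COc1cc([C@@H]2OC[C@@H]([C@H](O[Si](C)(C)C(C)(C)C)c3cc(OC)c(OCC=C)c(OC)c3)C2C=O)ccc1OCc1ccccc1
A4 | alternative 2 | 2-aryl-4,5-dihydro-1,3-dioxepine acetal carrying the C7' arm on C8' (acetal carbon unassigned) | COc1cc(C2OC[C@@H]([C@H](O[Si](C)(C)C(C)(C)C)c3cc(OC)c(OCC=C)c(OC)c3)C=CO2)ccc1OCc1ccccc1
A5 | alternative 3 | exo,endo-diaryl furofuranone with the lactone carbonyl at C9' | COc1cc([C@@H]2OC(=O)[C@@H]3[C@H]2CO[C@@H]3c2cc(OC)c(OCC=C)c(OC)c2)ccc1OCc1ccccc1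
A6 | alternative 3 | (R)-5-[4-(benzyloxy)-3-methoxyphenyl]furan-2(5H)-one | COc1cc([C@@H]2OC(=O)C=C2)ccc1OCc1ccccc1
A7 | alternative 3 | [[4-(allyloxy)-3,5-dimethoxyphenyl](methoxy)methoxy]methyl(trimethyl)silane (silylmethyl mixed acetal) | COC(OC[Si](C)(C)C)c1cc(OC)c(OCC=C)c(OC)c1
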